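**Plan**

1. Numbering (onocerane): left decalin C1–C10 with C8=C26H2; linker C11–C12; ring B′ = C13, C14, C15, C16, C17, C18 (C13=C14, CH3-27 on C14); ring A′ = C17–C22 (CH3-28 on C18). In the given structure the left decalin is trans-fused (5S,9S,10S), but the right one is cis-fused (17R,18S): H-17 and CH3-28 lie on the same face.
2. Retrosynthetic cuts, in order: C8=C26 ⇐ 8α-OH (the lactone oxygen of sclareolide); C13=C14 with C12H2 ⇐ tertiary allylic alcohol at C14 with exocyclic C12=C13 (reductive 1,3-transposition); ring bond C13–C18 ⇐ Pd–H cycloisomerization of a 1,7-enyne; C13–C14 ⇐ acetylide plus methyl ketone.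
3. Enabling feature: the tetrasubstituted C13=C14 sits directly on the quaternary C18 of a cis ring fusion next to C17–H. This is the imprint of a syn-carbopalladation of the C18=C19 bond of an α-cyclogeranyl ring (ring A′) by an alkenyl-palladium on C13 that is tethered through C14–C16 to C17.
4. Forward: (+)-sclareolide → lactol → C17 alkynol (rings A/B); (R)-α-ionone → dihydro-α-ionone (ring A′); acetylide addition joins all 30 carbons; ring B′ is closed last; then deoxygenation with transposition at C14, saturation of the ring-A′ alkene, and dehydration to the exocyclic methylene.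
5. Stereochemistry: C5, C9, C10 come from sclareolide and C17 from (R)-α-ionone; C18 is set by substrate control in the key step (cis delivery from the C17 tether); the carbinol C14 is a relay centre whose configuration is erased.

Key step: step 5

Assumption: (R)-(+)-α-ionone (the natural enantiomer) is taken as a commercial starting material of high enantiomeric purity; this purity limits the diastereomeric purity after step 4.

**Route**

Step 1
Reactants: 1 (+)-sclareolide
Product: 2 sclareolide lactol (8α,12-epoxy-12-ol; both anomers)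
Conditions: DIBAL-H (1.1 equiv), CH2Cl2, −78 °C; aq. Rochelle salt
Reagents that add atoms: none
Why: Partial DIBAL-H reduction of a γ-lactone stops at the lactol because the tetrahedral aluminate is stable at −78 °C; no stereocentre of 1 is touched.

Step 2
Reactants: 2 sclareolide lactol
Product: 3 alkynol (1R,2R,4aS,8aS)-2,5,5,8a-tetramethyl-1-(prop-2-yn-1-yl)decahydronaphthalen-2-ol
Conditions: Bestmann–Ohira reagent (1.3 equiv), K2CO3 (2 equiv), MeOH, 0 °C → rt
Reagents that add atoms: Bestmann–Ohira reagent, dimethyl (1-diazo-2-oxopropyl)phosphonate, CC(=O)C(=[N+]=[N-])P(=O)(OC)OC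
Why: Seyferth–Gilbert homologation: the lactol reacts through its open 8-hydroxy-12-aldehyde form, C12 becomes the internal alkyne carbon and the reagent supplies C13, while the mild K2CO3/MeOH medium leaves the tertiary 8α-OH and all stereocentres untouched.

Step 3
Reactants: 4 (R)-(+)-α-ionone
Product: 5 (R)-dihydro-α-ionone, 4-[(1R)-2,6,6-trimethylcyclohex-2-en-1-yl]butan-2-one
Conditions: H2 (1 atm), RhCl(PPh3)3 (5 mol %), benzene, rt
Reagents that add atoms: none
Why: Chemoselective homogeneous hydrogenation with Wilkinson's catalyst should reduce the disubstituted enone C=C much faster than the trisubstituted ring alkene and, being neutral and non-isomerising, should not epimerise the allylic C17–H.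

Step 4
Reactants: 3 alkynol; 5 (R)-dihydro-α-ionone
Product: 7 enyne diol (1R,2R,4aS,8aS)-1-{4-hydroxy-4-methyl-6-[(1R)-2,6,6-trimethylcyclohex-2-en-1-yl]hex-2-yn-1-yl}-2,5,5,8a-tetramethyldecahydronaphthalen-2-ol (both C14 epimers), via dilithio alkynolate 6 (not isolated)
Conditions: 3, n-BuLi (2.1 equiv), THF, −78 → 0 °C; then 5, −78 °C → rt; aq. NH4Cl
Reagents that add atoms: none
Why: 1,2-Addition of a lithium acetylide to a methyl ketone (the second equivalent of base covers the tertiary OH) forms C13–C14 and the tertiary propargylic carbinol, whose uncontrolled configuration is erased in step 6.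

Step 5
Reactants: 7 enyne diol
Product: 8 (5S,8R,9R,10S,12Z,17R,18S)-onocera-12,19-diene-8,14-diol (C14 epimers; ring B′ closed and cis-fused to ring A′, exocyclic C12=C13, C19=C20 in ring A′)
Conditions: Pd2(dba)3·CHCl3 (5 mol %), P(o-tol)3 (10 mol %), AcOH (1 equiv), degassed benzene, 60–80 °C
Reagents that add atoms: none
Why: A hydridopalladium acetate (from Pd(0) and AcOH) adds syn across C12≡C13 with Pd on C13; the alkenyl-palladium then inserts the C18=C19 bond of ring A′ to form C13–C18, and syn β-hydride elimination from C20 releases the 1,4-diene and regenerates Pd–H. The closest known reaction type is the Pd-catalysed Alder-ene cycloisomerization of 1,n-enynes, whose ring-forming event is an intramolecular Heck insertion of the kind used to build cis-fused decalins with an angular quaternary carbon. Ring B′ (C13–C18) closes in the 6-exo-trig mode and no other ring is formed. The only new stereocentre, quaternary C18, is controlled by C17: the three-atom tether C14–C16 on C17 can deliver C13 only to the alkene face syn to C16, so CH3-28 ends cis to H-17 (cis fusion, 18S); the Z geometry of C12=C13 follows from syn hydropalladation and is lost in step 6. The step needs Pd on C13 and insertion at the methyl-bearing C18: hydropalladation is reversible and only the C13–Pd isomer can cyclize, ring size favours 6-exo over 7-endo, and C18 carries no hydrogen so elimination can only go towards C20. Any C19=C20/C20=C21 positional isomers from Pd–H re-addition would converge in step 7.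

Step 6
Reactants: 8 diene diol
Product: 9 (5S,8R,9R,10S,17R,18S)-onocera-13,19-dien-8-ol
Conditions: Et3SiH (10 equiv), BF3·OEt2 (3 equiv), CH2Cl2, −78 → −30 °C
Reagents that add atoms: none
Why: Ionic hydrogenation with 1,3-transposition: BF3 ionises the tertiary allylic C14–OH to the C12–C13–C14 allyl cation and Et3SiH should deliver hydride to the less hindered secondary terminus C12, leaving the tetrasubstituted C13=C14, while the isolated tertiary 8-OH and the disubstituted C19=C20 should not ionise at this temperature and any 8,12-ether from O-8 capture should re-ionise to the same cation.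

Step 7
Reactants: 9 dienol
Product: 10 (5S,8R,9R,10S,17R,18S)-onocer-13-en-8-ol
Conditions: H2 (1 atm), 5% Pt/C, EtOAc, rt
Reagents that add atoms: none
Why: Catalytic hydrogenation should be selective for the cis-disubstituted ring-A′ alkene, since the tetrasubstituted C13=C14 flanked by quaternary C18 is not reduced at 1 atm; no stereocentre is created (C19 and C20 become CH2).

Step 8
Reactants: 10 enol
Product: 12 target (5S,9S,10S,17R,18S)-onocera-8(26),13-diene, via 8-O-chlorosulfite 11 (not isolated)
Conditions: SOCl2 (2 equiv), pyridine (excess), CH2Cl2, −78 → 0 °C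
Reagents that add atoms: none
Why: E2 dehydration of the chlorosulfite by pyridine: the equatorial 8α-oxygen has no anti-periplanar ring hydrogen on C7 or C9, so the proton should be taken from the C8 methyl (C26) to give the exocyclic alkene, and the tetrasubstituted C13=C14 is inert.

**Compound list**

1 | (+)-sclareolide, (3aR,5aS,9aS,9bR)-3a,6,6,9a-tetramethyldecahydronaphtho[2,1-b]furan-2(1H)-one | C[C@@]12CC[C@H]3C(C)(C)CCC[C@]3(C)[C@H]1CC(=O)O2 | starting material
2 | sclareolide lactol, (3aR,5aS,9aS,9bR)-3a,6,6,9a-tetramethyldodecahydronaphtho[2,1-b]furan-2-ol (both anomers) | C[C@@]12CC[C@H]3C(C)(C)CCC[C@]3(C)[C@H]1CC(O)O2 | intermediate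
3 | alkynol, (1R,2R,4aS,8aS)-2,5,5,8a-tetramethyl-1-(prop-2-yn-1-yl)decahydronaphthalen-2-ol | C[C@@]1(O)CC[C@H]2C(C)(C)CCC[C@]2(C)[C@H]1CC#C | intermediate
4 | (R)-(+)-α-ionone, (3E)-4-[(1R)-2,6,6-trimethylcyclohex-2-en-1-yl]but-3-en-2-one | CC(=O)/C=C/[C@@H]1C(C)(C)CCC=C1C | starting material
5 | (R)-dihydro-α-ionone, 4-[(1R)-2,6,6-trimethylcyclohex-2-en-1-yl]butan-2-one | CC(=O)CC[C@@H]1C(C)(C)CCC=C1C | intermediate
6 | dilithio alkynolate of 3 (lithium 8-alkoxide, lithium C13-acetylide) | C[C@@]1(O[Li])CC[C@H]2C(C)(C)CCC[C@]2(C)[C@H]1CC#C[Li] | intermediate (not isolated)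
7 | enyne diol, (1R,2R,4aS,8aS)-1-{4-hydroxy-4-methyl-6-[(1R)-2,6,6-trimethylcyclohex-2-en-1-yl]hex-2-yn-1-yl}-2,5,5,8a-tetramethyldecahydronaphthalen-2-ol (C14 epimers) | C[C@@]1(O)CC[C@H]2C(C)(C)CCC[C@]2(C)[C@H]1CC#CC(C)(O)CC[C@@H]1C(C)(C)CCC=C1C | intermediate
8 | (5S,8R,9R,10S,12Z,17R,18S)-onocera-12,19-diene-8,14-diol (C14 epimers; right decalin cis-fused) | C[C@@]1(O)CC[C@H]2C(C)(C)CCC[C@]2(C)[C@H]1C/C=C1\C(C)(O)CC[C@@H]2C(C)(C)CC=C[C@]12C | intermediate
9 | (5S,8R,9R,10S,17R,18S)-onocera-13,19-dien-8-ol | C[C@@]1(O)CC[C@H]2C(C)(C)CCC[C@]2(C)[C@H]1CCC1=C(C)CC[C@@H]2C(C)(C)CC=C[C@]12C | intermediate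
10 | (5S,8R,9R,10S,17R,18S)-onocer-13-en-8-ol | C[C@@]1(O)CC[C@H]2C(C)(C)CCC[C@]2(C)[C@H]1CCC1=C(C)CC[C@@H]2C(C)(C)CCC[C@]12C | intermediate
11 | 8-O-chlorosulfite of 10 | C[C@@]1(OS(Cl)=O)CC[C@H]2C(C)(C)CCC[C@]2(C)[C@H]1CCC1=C(C)CC[C@@H]2C(C)(C)CCC[C@]12C | intermediate (not isolated)
12 | (5S,9S,10S,17R,18S)-onocera-8(26),13-diene | C=C1CC[C@H]2C(C)(C)CCC[C@]2(C)[C@H]1CCC1=C(C)CC[C@@H]2C(C)(C)CCC[C@]12C | target

**Step count and risks**

Total steps: 8. Longest linear sequence: 7 (steps 1, 2, 4, 5, 6, 7, 8).

Steps most likely to fail: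

Step 5. The alkenyl-palladium may not form on C13, or may not insert into the hindered, methyl-bearing C18=C19 bond before other channels take over. Those channels are Pd-promoted addition of the 8-OH across the alkyne, β-hydroxide elimination to an allene, and Pd–H migration of the ring alkene. The fallback sets out from 7 and fixes the metal position by a stoichiometric alkenyl halide. An O-directed radical hydrostannation (Ph3SnH, cat. Et3B/air, toluene, rt) should place tin on C13 next to the carbinol and give the (12Z)-13-triphenylstannyl allylic diol F1. Iododestannylation (I2, CH2Cl2, 0 °C) should give the (12Z)-13-iodo allylic diol F2. An intramolecular 6-exo Heck reaction (Pd(OAc)2, PPh3, Ag2CO3, MeCN, 80 °C) should then close ring B′ with the same cis delivery and give the (12E)-isomer of 8, F3. F3 under the conditions of step 6 should give 9, where the fallback rejoins the route.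

Step 6. Capture of the allyl cation by O-8 may outrun hydride transfer and stall at the cyclic ether, and forcing conditions risk ionisation of the tertiary 8-OH or over-reduction of the new alkene. The fallback sets out from 8 and makes the ether on purpose. Catalytic camphorsulfonic acid (CH2Cl2, 0 °C) should ionise C14–OH and let O-8 close on C12 to give the 8,12-epoxy-onocera-13,19-diene (cyclic allylic ether) F4. Lithium in NH3/THF with t-BuOH at −78 °C should then cleave the allylic C12–O bond and protonate the allyl anion at C12, giving 9; isolated alkenes are inert to these conditions.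

Step 8. Regiocontrol may be lost in the elimination through E1 leakage, giving endocyclic C7=C8 or C8=C9 isomers. The fallback sets out from 10 and uses a thermal syn-elimination. KH, CS2, then MeI (THF, 0 °C) should give the 8-O-(S-methyl) xanthate F5. On warming (toluene, 80–110 °C) F5 should undergo Chugaev elimination, which can reach a syn hydrogen most easily on the C8 methyl, to give 12.

**Further compounds**

F1 | step 5 | (12Z)-13-(triphenylstannyl) alkene from 7 (C12H=C13(SnPh3); 8,14-diol; ring A′ C18=C19; C14 epimers) | C[C@@]1(O)CC[C@H]2C(C)(C)CCC[C@]2(C)[C@H]1C/C=C(\[Sn](c1ccccc1)(c1ccccc1)c1ccccc1)C(C)(O)CC[C@@H]1C(C)(C)CCC=C1C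
F2 | step 5 | (12Z)-13-iodo alkene from F1 (C12H=C13(I); 8,14-diol; ring A′ C18=C19; C14 epimers) | C[C@@]1(O)CC[C@H]2C(C)(C)CCC[C@]2(C)[C@H]1C/C=C(\I)C(C)(O)CC[C@@H]1C(C)(C)CCC=C1C
F3 | step 5 | (5S,8R,9R,10S,12E,17R,18S)-onocera-12,19-diene-8,14-diol (12E isomer of 8) | C[C@@]1(O)CC[C@H]2C(C)(C)CCC[C@]2(C)[C@H]1C/C=C1/C(C)(O)CC[C@@H]2C(C)(C)CC=C[C@]12C
F4 | step 6 | (5S,8R,9R,10S,17R,18S)-8,12-epoxy-onocera-13,19-diene (C12 epimers) | C[C@@]12CC[C@H]3C(C)(C)CCC[C@]3(C)[C@H]1CC(O2)C1=C(C)CC[C@@H]2C(C)(C)CC=C[C@]12C
F5 | step 8 | 8-O-(S-methyl) xanthate of 10 | C[C@@]1(OC(=S)SC)CC[C@H]2C(C)(C)CCC[C@]2(C)[C@H]1CCC1=C(C)CC[C@@H]2C(C)(C)CCC[C@]12C
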